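**Retrosynthetic overview**

- Target ⇒ its 7,4'-bis-silyl ether ⇒ (aromatic Claisen, O5→C6, through a dearomatised cyclohexadienone) the 5-O-prenyl ether of the protected dihydroflavonol. The 1,1-dimethylallyl group is delivered from the only oxygen whose sole free ortho carbon is C6.
- 5-O-prenyl dihydroflavonol ⇒ flat 5-prenyloxy-7-silyloxychromone + a 4-silyloxyphenylzinc reagent. Enantioselective Rh-catalysed arylation dearomatises the γ-pyrone ring with silyl trapping (sets C2); Rubottom oxidation of the enol silane then sets C3 trans.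
- Chromone ⇒ 5,7-dihydroxychromone (7-O-silylation, 5-O-prenylation) ⇒ 2',4',6'-trihydroxyacetophenone + one carbon from DMF.
- Ring order: ring A is bought; the pyranone ring C is closed first; ring B is attached intact in the arylation step.

Assumptions: (S)-BINAP is taken to deliver the aryl group to the same enone face as in its cyclohexenone and 4-quinolone arylations, which corresponds to the (2S) enol silane needed here; this is an analogy and the first run is checked by chiral HPLC/CD. The titrated DMDO stock solution in acetone is made separately and not counted as a step.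

**Step 1**
Reactants: 1 1-(2,4,6-trihydroxyphenyl)ethanone (2',4',6'-trihydroxyacetophenone)
Product: 2 5,7-dihydroxy-4H-chromen-4-one
Conditions: BF3·OEt2 (4 equiv), DMF, 0 °C to rt; MsCl (3 equiv), DMF, 70–90 °C; H2O
Reagents that add atoms: N,N-dimethylformamide, CN(C)C=O (the C2–H carbon)
Why: Bass-type chromone synthesis: the BF2-chelated methyl ketone is C-formylated by the Vilsmeier-type salt from DMF/MsCl and the aminomethylene ketone closes onto an ortho OH with loss of dimethylamine; the two ortho OH groups of 1 are equivalent, so only one chromone can form and no stereocentre is created.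

**Step 2**
Reactants: 2 5,7-dihydroxy-4H-chromen-4-one
Product: 3 7-(tert-butyldimethylsilyloxy)-5-hydroxy-4H-chromen-4-one
Conditions: TBSCl (1.1 equiv), imidazole (2.2 equiv), DMF, 0 °C to rt
Reagents that add atoms: tert-butyldimethylsilyl chloride, CC(C)(C)[Si](C)(C)Cl
Why: Selective silylation: the 7-OH is the most acidic, unhindered phenol, whereas the 5-OH is locked in a hydrogen bond to C4=O and does not react with TBSCl/imidazole.

**Step 3**
Reactants: 3 7-(tert-butyldimethylsilyloxy)-5-hydroxy-4H-chromen-4-one; 4 3-methylbut-2-en-1-ol (prenol)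
Product: 5 7-(tert-butyldimethylsilyloxy)-5-(3-methylbut-2-enyloxy)-4H-chromen-4-one
Conditions: PPh3 (1.5 equiv), DIAD (1.5 equiv), THF, 0 °C to rt
Reagents that add atoms: none
Why: Mitsunobu etherification of the chelated 5-OH with a primary allylic alcohol under neutral conditions, which gives O-alkylation only (no C-prenylation) and leaves the aryl silyl ether intact, as known for the 5-OH of 7-O-protected flavanones.

**Step 4 (key step)**
Reactants: 5 7-(tert-butyldimethylsilyloxy)-5-(3-methylbut-2-enyloxy)-4H-chromen-4-one; 6 (4-bromophenoxy)(tert-butyl)dimethylsilane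
Product: 11 (2R,3R)-7-(tert-butyldimethylsilyloxy)-2-[4-(tert-butyldimethylsilyloxy)phenyl]-3-hydroxy-5-(3-methylbut-2-enyloxy)chroman-4-one, via aryllithium 7 (not isolated), via arylzinc chloride 8 (not isolated), via silyl enol ether 9 (not isolated), via 3-silyloxy ketone 10 (not isolated)
Conditions: 6 (2.5 equiv), n-BuLi, THF, –78 °C; ZnCl2, –78 to 0 °C; then 5, [RhCl(C2H4)2]2 (3.5 mol %), (S)-BINAP (7.7 mol %), TMSCl (2.5 equiv), THF, 20 °C; filter (Florisil, pentane/Et3N); DMDO (1.1 equiv), acetone/CH2Cl2, –78 °C; citric acid, MeOH, 0 °C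
Reagents that add atoms: dimethyldioxirane, CC1(C)OO1 (the 3-OH oxygen of 11); chlorotrimethylsilane, C[Si](C)(C)Cl (TMS of 9 and 10 only); zinc chloride, Cl[Zn]Cl (ZnCl of 8 only); n-butyllithium, [Li]CCCC (Li of 7 only)
Why: Proposed new method: an aryl–Rh(I)/(S)-BINAP species adds to C2 of the benzo-γ-pyrone, breaking the cyclic conjugation of the pyrone ring, and TMSCl silylates the Rh oxa-π-allyl faster than it can ring-open by β-aryloxide loss, giving enol silane 9 with the (2S) centre set by the ligand; DMDO then oxygenates C3 of this very electron-rich enol ether on the face anti to the C2 aryl group (Rubottom oxidation, expected to be much faster at –78 °C than epoxidation of the allyl-ether-deactivated prenyl alkene), so the 3-OH ends trans to the aryl group, i.e. (2R,3R); the closest known reactions are the Rh/BINAP-catalysed asymmetric 1,4-addition of arylzinc chlorides with TMSCl to 4-quinolones and 2,3-dihydro-4-pyridones, the Rh-catalysed asymmetric arylation of chromones with arylboronic acids, and the Rubottom oxidation of flavanone silyl enol ethers to trans-3-hydroxyflavanones.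

**Step 5**
Reactants: 11 (2R,3R)-7-(tert-butyldimethylsilyloxy)-2-[4-(tert-butyldimethylsilyloxy)phenyl]-3-hydroxy-5-(3-methylbut-2-enyloxy)chroman-4-one
Product: 13 (2R,3R)-7-(tert-butyldimethylsilyloxy)-2-[4-(tert-butyldimethylsilyloxy)phenyl]-3,5-dihydroxy-6-(2-methylbut-3-en-2-yl)chroman-4-one, via C6 dienone 12 (not isolated)
Conditions: Eu(fod)3 (10 mol %), CHCl3 (EtOH-free), 45–50 °C, stop at full conversion; SiO2 separation from the 8-prenyl isomer
Reagents that add atoms: none
Why: Eu(III)-catalysed aromatic Claisen rearrangement, a known reaction of 5-O-prenylflavanones: Eu bound in the O3/O4/O5 pocket accelerates the [3,3] shift of the prenyl group to C6, the only free ortho carbon, giving dearomatised dienone 12, which tautomerises to the phenol; the stereocentres are not involved, and the mild temperature is chosen to hold the product at the ortho stage, the 8-prenyl isomer from a subsequent Cope shift being the expected co-product.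

**Step 6**
Reactants: 13 (2R,3R)-7-(tert-butyldimethylsilyloxy)-2-[4-(tert-butyldimethylsilyloxy)phenyl]-3,5-dihydroxy-6-(2-methylbut-3-en-2-yl)chroman-4-one
Product: 14 (2R,3R)-3,5,7-trihydroxy-2-(4-hydroxyphenyl)-6-(2-methylbut-3-en-2-yl)chroman-4-one
Conditions: TBAF (2.5 equiv), AcOH (3 equiv), THF, 0 °C, Ar; pH 5–6 work-up
Reagents that add atoms: none
Why: Fluoride cleavage of both aryl silyl ethers, buffered with AcOH so that the dihydroflavonol is neither epimerised or oxidised by base nor the 1,1-dimethylallyl group cyclised onto a flanking phenol by acid; C2 and C3 are untouched.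

**Compound list**

1 | 1-(2,4,6-trihydroxyphenyl)ethanone | CC(=O)c1c(O)cc(O)cc1O | starting material
2 | 5,7-dihydroxy-4H-chromen-4-one | O=c1ccoc2cc(O)cc(O)c12 | intermediate
3 | 7-(tert-butyldimethylsilyloxy)-5-hydroxy-4H-chromen-4-one | O=c1ccoc2cc(O[Si](C)(C)C(C)(C)C)cc(O)c12 | intermediate
4 | 3-methylbut-2-en-1-ol | CC(C)=CCO | starting material
5 | 7-(tert-butyldimethylsilyloxy)-5-(3-methylbut-2-enyloxy)-4H-chromen-4-one | O=c1ccoc2cc(O[Si](C)(C)C(C)(C)C)cc(OCC=C(C)C)c12 | intermediate
6 | (4-bromophenoxy)(tert-butyl)dimethylsilane | CC(C)(C)[Si](C)(C)Oc1ccc(Br)cc1 | starting material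
7 | [4-(tert-butyldimethylsilyloxy)phenyl]lithium | [Li]c1ccc(O[Si](C)(C)C(C)(C)C)cc1 | intermediate
8 | [4-(tert-butyldimethylsilyloxy)phenyl]zinc chloride | Cl[Zn]c1ccc(O[Si](C)(C)C(C)(C)C)cc1 | intermediate
9 | (2S)-7-(tert-butyldimethylsilyloxy)-2-[4-(tert-butyldimethylsilyloxy)phenyl]-5-(3-methylbut-2-enyloxy)-4-(trimethylsilyloxy)-2H-chromene | CC(C)=CCOc1cc(O[Si](C)(C)C(C)(C)C)cc2c1C(O[Si](C)(C)C)=C[C@@H](c1ccc(O[Si](C)(C)C(C)(C)C)cc1)O2 | intermediate
10 | (2R,3R)-7-(tert-butyldimethylsilyloxy)-2-[4-(tert-butyldimethylsilyloxy)phenyl]-5-(3-methylbut-2-enyloxy)-3-(trimethylsilyloxy)chroman-4-one | CC(C)=CCOc1cc(O[Si](C)(C)C(C)(C)C)cc2c1C(=O)[C@H](O[Si](C)(C)C)[C@@H](c1ccc(O[Si](C)(C)C(C)(C)C)cc1)O2 | intermediate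
11 | (2R,3R)-7-(tert-butyldimethylsilyloxy)-2-[4-(tert-butyldimethylsilyloxy)phenyl]-3-hydroxy-5-(3-methylbut-2-enyloxy)chroman-4-one | CC(C)=CCOc1cc(O[Si](C)(C)C(C)(C)C)cc2c1C(=O)[C@H](O)[C@@H](c1ccc(O[Si](C)(C)C(C)(C)C)cc1)O2 | intermediate
12 | (2R,3R)-7-(tert-butyldimethylsilyloxy)-2-[4-(tert-butyldimethylsilyloxy)phenyl]-3-hydroxy-6-(2-methylbut-3-en-2-yl)-2,3-dihydro-4H-chromene-4,5(6H)-dione (C6 epimers) | C=CC(C)(C)C1C(O[Si](C)(C)C(C)(C)C)=CC2=C(C1=O)C(=O)[C@H](O)[C@@H](c1ccc(O[Si](C)(C)C(C)(C)C)cc1)O2 | intermediate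
13 | (2R,3R)-7-(tert-butyldimethylsilyloxy)-2-[4-(tert-butyldimethylsilyloxy)phenyl]-3,5-dihydroxy-6-(2-methylbut-3-en-2-yl)chroman-4-one | C=CC(C)(C)c1c(O[Si](C)(C)C(C)(C)C)cc2c(c1O)C(=O)[C@H](O)[C@@H](c1ccc(O[Si](C)(C)C(C)(C)C)cc1)O2 | intermediate
14 | (2R,3R)-3,5,7-trihydroxy-2-(4-hydroxyphenyl)-6-(2-methylbut-3-en-2-yl)chroman-4-one | C=CC(C)(C)c1c(O)cc2c(c1O)C(=O)[C@H](O)[C@@H](c1ccc(O)cc1)O2 | target

**Step count and risks**

Total steps: 6. Longest linear sequence: 6 (1 → 2 → 3 → 5 → 11 → 13 → 14); 4 and 6 are bought and enter in steps 3 and 4.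

Most likely to fail, in this order:

Step 4. The arylzinc/TMSCl arylation has not been shown on chromones, so conversion, ee and the chemoselectivity of the oxidation are all untested. The fallback sets out from 5 and separates C–C from C–O bond formation. A base-free Rh(I)/chiral-diene (or electron-poor bisphosphine) addition of commercial 4-(tert-butyldimethylsilyloxy)phenylboronic acid in toluene–water gives the isolated flavanone (2S)-7-(tert-butyldimethylsilyloxy)-2-[4-(tert-butyldimethylsilyloxy)phenyl]-5-(3-methylbut-2-enyloxy)chroman-4-one F1. Soft enolisation of F1 (TMSOTf, Et3N, CH2Cl2, –78 °C; no free enolate, so no retro-oxa-Michael racemisation) gives enol silane 9, where the route is rejoined and the oxidation to 11 is run as before.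

Step 5. The ortho-dienone can undergo a Cope shift to C8 before it tautomerises, so the 8-prenyl isomer may dominate in an aprotic medium. The fallback sets out from 11 and changes both order and mechanism of proton transfer. Both silyl groups are removed first (TBAF/AcOH) to give (2R,3R)-3,7-dihydroxy-2-(4-hydroxyphenyl)-5-(3-methylbut-2-enyloxy)chroman-4-one F2. F2 is then rearranged without metal in a degassed protic medium (EtOH–H2O 1:1, about 110 °C, sealed tube), where hydrogen bonding accelerates the [3,3] shift and solvent proton relay should tautomerise the ortho-dienone faster than it can undergo the Cope shift. This comes back to the route at 14 directly.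

Step 1. The unprotected triphenol may be over-formylated (3-formylchromone) or give a low yield. The fallback sets out from 1 and protects first: TBSCl/imidazole silylates the unchelated 4-OH to give 1-[4-(tert-butyldimethylsilyloxy)-2,6-dihydroxyphenyl]ethanone F3. Condensation with DMF dimethyl acetal (toluene, 80 °C) gives (E)-1-[4-(tert-butyldimethylsilyloxy)-2,6-dihydroxyphenyl]-3-(dimethylamino)prop-2-en-1-one F4. Cyclisation of F4 with AcOH (loss of dimethylamine) comes back to the route at 3, bypassing 2.

**Further compounds**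

F1 | step 4 | (2S)-7-(tert-butyldimethylsilyloxy)-2-[4-(tert-butyldimethylsilyloxy)phenyl]-5-(3-methylbut-2-enyloxy)chroman-4-one | CC(C)=CCOc1cc(O[Si](C)(C)C(C)(C)C)cc2c1C(=O)C[C@@H](c1ccc(O[Si](C)(C)C(C)(C)C)cc1)O2
F2 | step 5 | (2R,3R)-3,7-dihydroxy-2-(4-hydroxyphenyl)-5-(3-methylbut-2-enyloxy)chroman-4-one | CC(C)=CCOc1cc(O)cc2c1C(=O)[C@H](O)[C@@H](c1ccc(O)cc1)O2
F3 | step 1 | 1-[4-(tert-butyldimethylsilyloxy)-2,6-dihydroxyphenyl]ethanone | CC(=O)c1c(O)cc(O[Si](C)(C)C(C)(C)C)cc1O
F4 | step 1 | (E)-1-[4-(tert-butyldimethylsilyloxy)-2,6-dihydroxyphenyl]-3-(dimethylamino)prop-2-en-1-one | CN(C)/C=C/C(=O)c1c(O)cc(O[Si](C)(C)C(C)(C)C)cc1O
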